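The constants of this flask were not given, so I worked from one figure the readings do give: w, the odds of L against Q lost to anything else, per mM of G charged (a selectivity factor of my own). The loss is whatever has been fed and is neither L nor Q.

| flask | Q | G | temperature | remark | time |
|---|---|---|---|---|---|
| Saturday's | 0.46 M (fed, over 30 min) | 2.4 mM | 84 °C | run made earlier; the fed solution adds 0.50 times the starting volume |  |
| Thursday's | 0.46 M (fed, over 30 min) | 4.6 mM | 92 °C | run made earlier; the fed solution adds 0.50 times the starting volume |  |
| teal | 0.46 M | 3.0 mM | 95 °C | everything together at the start, the whole solution of Q included, so that from the start the volume is larger by 0.50 times the starting volume | 80 min |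
| ochre | 0.46 M (fed, over 30 min) | 6.4 mM | 80 °C | the fed solution adds 0.50 times the starting volume | 80 min |

| run | time / min | L / % | Q / % |
|---|---|---|---|
| Saturday's | 3.00 | 0.5 | 8.6 |
| Saturday's | 8.00 | 4.6 | 19.9 |
| Saturday's | 15.0 | 12.8 | 31.2 |
| Saturday's | 40.0 | 37.9 | 30.4 |
| Thursday's | 1.50 | 0 | 4.9 |
| Thursday's | 4.00 | 2.9 | 8.9 |
| Thursday's | 8.00 | 8.2 | 14.8 |
| Thursday's | 20.0 | 25.3 | 25.3 |

(each reading ± 1 percentage point)

- the flask that ends with the higher amount of L, in percent of the Q charged, or "neither" when 2 percentage points or less lies between them (teal / ochre / neither)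
- final L, as a percentage of the Q charged, in teal
- final L, as a percentage of the Q charged, in ochre

- amounts are per litre of the starting volume; all of the dose is in the solution fed
- percentages count the whole charge, also what has not yet gone in

As readings, Saturday's run at 40.0 min, its feed finished, gives w = 0.498 mM⁻¹. Thursday's run at 20.0 min, with 66.7% of the Q fed, gives 0.342 mM⁻¹.

I took the settings one at a time, by hand. More G should raise the odds, so I took them as proportional to the G charged; this was an assumption, since the two runs changed G and temperature together. Next, on that assumption, w as read was lower at 92 °C than at 84 °C. Working in logarithms, I carried that fall on in proportion to the degrees, which gave 0.297 mM⁻¹ at teal's 95 °C: this is w for teal, the odds of L against loss per mM of G. For ochre at 80 °C it gave 0.601 mM⁻¹. No run had its Q in at the start, so I used the fed figure for teal unchanged, as a guess. Last, I took 80 min as long enough to use up the Q in both flasks, which makes L the odds over one plus the odds. So I expected 47.2% in teal and 79.4% in ochre, and ochre ahead by more than the margin.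

The forecast chose ochre, with 43% for teal and 79% for ochre, holding that in teal “decay and side loss compete strongly”. My teal figure was higher than that, and my ochre figure stood close to it.

The flasks gave 52.2% of L in teal and 63.7% in ochre, so ochre ended higher.

    2 G → J (k = 10.0 M⁻¹ min⁻¹, Ea = 59.0 kJ mol⁻¹)
    Q → D (k = 0.0150 min⁻¹, Ea = 119 kJ mol⁻¹)
    Q + G → G + L (k = 29.0 M⁻¹ min⁻¹, Ea = 58.0 kJ mol⁻¹)
    2 Q → Z (k = 0.00470 M⁻¹ min⁻¹, Ea = 81.0 kJ mol⁻¹)
    (constants at 80 °C)

Teal's own w at the end came to 0.364 mM⁻¹, higher than my 0.297 mM⁻¹. Ochre, with 7.62% of its Q still there, came to 0.348 mM⁻¹, lower than my 0.601 mM⁻¹, and below teal's figure too. The neighbouring flask is teal with 0.0051 M of G. My 0.297 mM⁻¹ gives it odds of 1.51, so 60.2% of L. That flask ended with 63.0%.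

The readings stem from a simulated flask for an exercise; noise was put on by code.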